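**Plan**
- The pyranone is cut last, at C4–C5 and O1–C2. Its C2–C3–C4 is a malonyl unit whose middle carbon C3 already carries the bridging CH2, and C5–C6–O1 with the methyl and ethyl groups is an enol of pentan-3-one.
- Earlier cuts: the two aryl acetates, the chromene C6–CH2 bond (Michael addition to a methylidene malonate), the chromene pyran ring (C4a–C4 and O1–C2, from prenal) and the aryl–acyl bond.
- Forward: acylphloroglucinol, then the 2H-chromene ring, then the malonate arm at C6, then acetates and malonyl dichloride, then the pyranone ring, then deacetylation.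
- Stereochemistry: the single stereocentre comes from (S)-2-methylbutanoic acid and is carried through; no strong base or hot acid is used while the phenols next to the ketone are capped.

Key step: step 10

Remark: chromene atoms are numbered O1, C2–C4, C4a, C5–C8, C8a and pyranone atoms O1, C2–C6; the enol silane is drawn Z, but pentan-3-one is symmetrical, so any E/Z mixture gives the same ring.

**Step 1**
Reactants: 1 (S)-2-methylbutanoic acid
Product: 2 (S)-2-methylbutanoyl chloride
Conditions: (COCl)2, DMF (cat.), CH2Cl2, 0 °C → rt; used as a solution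
Reagents that add atoms: oxalyl chloride, O=C(Cl)C(=O)Cl
Why: DMF-catalysed (Vilsmeier-type) acid chloride formation runs without base, so the α-stereocentre cannot racemise through a ketene.

**Step 2**
Reactants: 2 (S)-2-methylbutanoyl chloride; 3 phloroglucinol (benzene-1,3,5-triol)
Product: 4 (2S)-2-methyl-1-(2,4,6-trihydroxyphenyl)butan-1-one
Conditions: AlCl3 (4 equiv), PhNO2–CH2Cl2, 0 °C → rt; ice/aq. HCl
Reagents that add atoms: none
Why: Friedel–Crafts acylation of the symmetrical triphenol can give only one regioisomer, the product ketone is deactivated towards a second acylation, and the low temperature should keep the aluminium-bound ketone from enolising at the stereocentre.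

**Step 3**
Reactants: 4 (2S)-2-methyl-1-(2,4,6-trihydroxyphenyl)butan-1-one; 5 3-methylbut-2-enal (prenal)
Product: 7 (2S)-1-(5,7-dihydroxy-2,2-dimethyl-2H-chromen-8-yl)-2-methylbutan-1-one, via o-quinone methide dienone 6 (not isolated)
Conditions: 5 (1.1 equiv), ethylenediammonium diacetate (10 mol %), toluene, reflux
Reagents that add atoms: none
Why: Amine-catalysed Knoevenagel-type condensation at a free ring carbon is followed by 6π-oxa-electrocyclisation of dienone 6; closure through the oxygen next to the acyl group is the expected course for acylphloroglucinols and leaves C6 as the only unsubstituted ring carbon.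

**Step 4**
Reactants: 8 di-tert-butyl malonate
Product: 9 di-tert-butyl 2-methylidenepropanedioate
Conditions: (CH2O)n, KOAc (cat.), Cu(OAc)2·H2O (cat.), AcOH, 95 °C; distillation
Reagents that add atoms: formaldehyde (as paraformaldehyde), C=O
Why: Knoevenagel condensation with formaldehyde and dehydration gives the methylidene malonate, and the bulky tert-butyl esters make it distillable and slow to polymerise.

**Step 5**
Reactants: 7 (2S)-1-(5,7-dihydroxy-2,2-dimethyl-2H-chromen-8-yl)-2-methylbutan-1-one; 9 di-tert-butyl 2-methylidenepropanedioate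
Product: 10 di-tert-butyl 2-({5,7-dihydroxy-2,2-dimethyl-8-[(2S)-2-methylbutanoyl]-2H-chromen-6-yl}methyl)propanedioate
Conditions: iPr2NEt (0.2 equiv), MeCN, 0 °C → rt, slow addition of 9 (1.05 equiv)
Reagents that add atoms: none
Why: In this Friedel–Crafts-type Michael addition the phenoxide of 7 attacks the acceptor terminus through C6, its only free ring carbon, any O-adduct should revert by retro-oxa-Michael reaction, and tert-butyl esters resist lactonisation by the flanking phenols.

**Step 6**
Reactants: 10 di-tert-butyl 2-({5,7-dihydroxy-2,2-dimethyl-8-[(2S)-2-methylbutanoyl]-2H-chromen-6-yl}methyl)propanedioate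
Product: 11 di-tert-butyl 2-({5,7-diacetoxy-2,2-dimethyl-8-[(2S)-2-methylbutanoyl]-2H-chromen-6-yl}methyl)propanedioate
Conditions: Ac2O, pyridine, DMAP (cat.), CH2Cl2, 0 °C → rt
Reagents that add atoms: acetic anhydride, CC(=O)OC(C)=O
Why: DMAP-catalysed O-acetylation caps both hindered phenols so that they cannot lactonise onto the malonyl carbons later, and pyridine is too weak a base to deprotonate the malonate C–H or the ketone α-carbon.

**Step 7**
Reactants: 11 di-tert-butyl 2-({5,7-diacetoxy-2,2-dimethyl-8-[(2S)-2-methylbutanoyl]-2H-chromen-6-yl}methyl)propanedioate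
Product: 12 2-({5,7-diacetoxy-2,2-dimethyl-8-[(2S)-2-methylbutanoyl]-2H-chromen-6-yl}methyl)propanedioic acid
Conditions: TFA–CH2Cl2 (1:3), 0 °C → rt; evaporation from toluene
Reagents that add atoms: none
Why: Acidolysis of the tert-butyl esters (loss of isobutene) frees the malonic acid without water or base, so the aryl acetates stay in place, and the electron-poor diacetoxy acyl chromene should tolerate brief contact with dilute TFA.

**Step 8**
Reactants: 12 2-({5,7-diacetoxy-2,2-dimethyl-8-[(2S)-2-methylbutanoyl]-2H-chromen-6-yl}methyl)propanedioic acid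
Product: 13 2-({5,7-diacetoxy-2,2-dimethyl-8-[(2S)-2-methylbutanoyl]-2H-chromen-6-yl}methyl)propanedioyl dichloride
Conditions: (COCl)2 (3 equiv), DMF (1 mol %), CH2Cl2, 0 °C → rt; evaporation, used crude
Reagents that add atoms: oxalyl chloride, O=C(Cl)C(=O)Cl
Why: DMF-catalysed (Vilsmeier-type) chlorination of both carboxylic acids gives only gaseous by-products, so the crude dichloride can be used directly, and the acetates block dihydrocoumarin formation.

**Step 9**
Reactants: 14 pentan-3-one
Product: 15 (Z)-trimethyl(pent-2-en-3-yloxy)silane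
Conditions: Me3SiCl, Et3N, DMF, 80 °C; pentane extraction, distillation
Reagents that add atoms: chlorotrimethylsilane, C[Si](C)(C)Cl
Why: Silylation of the ketone under equilibrating amine conditions (silyl enol ether formation) can give only one regioisomer because the ketone is symmetrical.

**Step 10**
Reactants: 13 2-({5,7-diacetoxy-2,2-dimethyl-8-[(2S)-2-methylbutanoyl]-2H-chromen-6-yl}methyl)propanedioyl dichloride; 15 (Z)-trimethyl(pent-2-en-3-yloxy)silane
Product: 17 6-[(6-ethyl-4-hydroxy-5-methyl-2-oxo-2H-pyran-3-yl)methyl]-2,2-dimethyl-8-[(2S)-2-methylbutanoyl]-2H-chromene-5,7-diyl diacetate, via acyclic 3,5-diketo acid chloride 16 (not isolated)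
Conditions: 15 (2.2 equiv), Et2O–CH2Cl2, −78 °C → rt, no base or catalyst
Reagents that add atoms: none
Why: The nucleophilic carbon of enol silane 15 attacks one acid chloride of 13 (directly or through the chlorocarbonyl ketene) and forms pyranone bond C4–C5 with loss of Me3SiCl; the ethyl ketone of the resulting 16 then enolises toward the methyl-bearing carbon, its oxygen closes onto the second acid chloride to form O1–C2 with loss of HCl, and the pyran-2,4-dione tautomerises to the 4-hydroxy-2-pyranone. The closest known reaction type is the uncatalysed formation of 4-hydroxy-2-pyranones from ketone trimethylsilyl enol ethers and malonyl dichlorides, including C-substituted ones. The single ring formed closes by a 6-exo-trig O-acylation (lactonisation). No stereocentre is created, since the two transient sp3 centres of 16 become sp2 ring carbons, and the (S)-centre of the side chain is a spectator under base-free, cold conditions. The step needs C- rather than O-acylation of the enol silane, which the soft silyl enol ether and the absence of base favour, and it needs the acid chlorides kept away from the phenol oxygens, which the two acetates secure; because pentan-3-one is symmetrical, methyl and ethyl can only end up on C5 and C6.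

**Step 11**
Reactants: 17 6-[(6-ethyl-4-hydroxy-5-methyl-2-oxo-2H-pyran-3-yl)methyl]-2,2-dimethyl-8-[(2S)-2-methylbutanoyl]-2H-chromene-5,7-diyl diacetate
Product: 18 6-ethyl-3-({5,7-dihydroxy-2,2-dimethyl-8-[(2S)-2-methylbutanoyl]-2H-chromen-6-yl}methyl)-4-hydroxy-5-methyl-2H-pyran-2-one (CNP0212387.1)
Conditions: NH3 (7 M in MeOH), 0 °C; aq. citric acid to pH 4
Reagents that add atoms: none
Why: Aminolysis of the two aryl acetates by ammonia leaves the pyranone untouched as its ammonium 4-olate, and once O7 is free the ketone is a vinylogous acid that should not enolise at the stereocentre.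

**Compound list**
1 | (S)-2-methylbutanoic acid | CC[C@H](C)C(=O)O | starting material
2 | (S)-2-methylbutanoyl chloride | CC[C@H](C)C(=O)Cl | intermediate
3 | phloroglucinol (benzene-1,3,5-triol) | Oc1cc(O)cc(O)c1 | starting material
4 | (2S)-2-methyl-1-(2,4,6-trihydroxyphenyl)butan-1-one | CC[C@H](C)C(=O)c1c(O)cc(O)cc1O | intermediate
5 | 3-methylbut-2-enal (prenal) | CC(C)=CC=O | starting material
6 | (2S)-1-[2,4-dihydroxy-5-(3-methylbut-2-en-1-ylidene)-6-oxocyclohexa-1,3-dien-1-yl]-2-methylbutan-1-one (o-quinone methide dienone, formed in situ) | CC[C@H](C)C(=O)C1=C(O)C=C(O)C(=CC=C(C)C)C1=O | intermediate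
7 | (2S)-1-(5,7-dihydroxy-2,2-dimethyl-2H-chromen-8-yl)-2-methylbutan-1-one | CC[C@H](C)C(=O)c1c(O)cc(O)c2c1OC(C)(C)C=C2 | intermediate
8 | di-tert-butyl malonate | CC(C)(C)OC(=O)CC(=O)OC(C)(C)C | starting material
9 | di-tert-butyl 2-methylidenepropanedioate | C=C(C(=O)OC(C)(C)C)C(=O)OC(C)(C)C | intermediate
10 | di-tert-butyl 2-({5,7-dihydroxy-2,2-dimethyl-8-[(2S)-2-methylbutanoyl]-2H-chromen-6-yl}methyl)propanedioate | CC[C@H](C)C(=O)c1c(O)c(CC(C(=O)OC(C)(C)C)C(=O)OC(C)(C)C)c(O)c2c1OC(C)(C)C=C2 | intermediate
11 | di-tert-butyl 2-({5,7-diacetoxy-2,2-dimethyl-8-[(2S)-2-methylbutanoyl]-2H-chromen-6-yl}methyl)propanedioate | CC[C@H](C)C(=O)c1c(OC(C)=O)c(CC(C(=O)OC(C)(C)C)C(=O)OC(C)(C)C)c(OC(C)=O)c2c1OC(C)(C)C=C2 | intermediate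
12 | 2-({5,7-diacetoxy-2,2-dimethyl-8-[(2S)-2-methylbutanoyl]-2H-chromen-6-yl}methyl)propanedioic acid | CC[C@H](C)C(=O)c1c(OC(C)=O)c(CC(C(=O)O)C(=O)O)c(OC(C)=O)c2c1OC(C)(C)C=C2 | intermediate
13 | 2-({5,7-diacetoxy-2,2-dimethyl-8-[(2S)-2-methylbutanoyl]-2H-chromen-6-yl}methyl)propanedioyl dichloride | CC[C@H](C)C(=O)c1c(OC(C)=O)c(CC(C(=O)Cl)C(=O)Cl)c(OC(C)=O)c2c1OC(C)(C)C=C2 | intermediate
14 | pentan-3-one | CCC(=O)CC | starting material
15 | (Z)-trimethyl(pent-2-en-3-yloxy)silane | C/C=C(/CC)O[Si](C)(C)C | intermediate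
16 | 2-({5,7-diacetoxy-2,2-dimethyl-8-[(2S)-2-methylbutanoyl]-2H-chromen-6-yl}methyl)-4-methyl-3,5-dioxoheptanoyl chloride (diastereomer mixture, formed in situ) | CC[C@H](C)C(=O)c1c(OC(C)=O)c(CC(C(=O)Cl)C(=O)C(C)C(=O)CC)c(OC(C)=O)c2c1OC(C)(C)C=C2 | intermediate
17 | 6-[(6-ethyl-4-hydroxy-5-methyl-2-oxo-2H-pyran-3-yl)methyl]-2,2-dimethyl-8-[(2S)-2-methylbutanoyl]-2H-chromene-5,7-diyl diacetate | CCc1oc(=O)c(Cc2c(OC(C)=O)c3c(c(C(=O)[C@@H](C)CC)c2OC(C)=O)OC(C)(C)C=C3)c(O)c1C | intermediate
18 | 6-ethyl-3-({5,7-dihydroxy-2,2-dimethyl-8-[(2S)-2-methylbutanoyl]-2H-chromen-6-yl}methyl)-4-hydroxy-5-methyl-2H-pyran-2-one | CCc1oc(=O)c(Cc2c(O)c3c(c(C(=O)[C@@H](C)CC)c2O)OC(C)(C)C=C3)c(O)c1C | target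

**Step count**
Total: 11 steps. Longest linear sequence: 9 steps (1, 2, 3, 5, 6, 7, 8, 10, 11); steps 4 and 9 prepare side components.

**Steps most likely to fail**

Step 10. O-acylation of the enol silane or ketene-type self-condensation of the dichloride may outrun C-acylation, and the HCl released may add to the chromene double bond. The fallback makes the pyranone on its own and closes the methylene bridge last; it sets out from 15 and 7 and comes back at 18. Enol silane 15 and parent malonyl dichloride (Et2O, −78 °C → rt) give, through 4-methyl-3,5-dioxoheptanoyl chloride F1, the known-type product 6-ethyl-4-hydroxy-5-methyl-2H-pyran-2-one F2. Dimethylmethylideneammonium iodide (MeCN, rt) converts it by a Mannich reaction into 3-[(dimethylamino)methyl]-6-ethyl-4-hydroxy-5-methyl-2H-pyran-2-one F3. Warming F3 with chromene 7 (dioxane, 60–80 °C) expels dimethylamine, and the resulting 6-ethyl-5-methyl-3-methylidene-2H-pyran-2,4(3H)-dione F4 is trapped by C6 of 7 in a Michael addition to give 18 without any phenol protection.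

Step 3. The dienone may close through the oxygen para to the acyl group, which would give the 6-acyl chromene, or a second enal may condense. The fallback blocks the para oxygen first; it sets out from 4 and comes back at 7. A Mitsunobu reaction (allyl alcohol, PPh3, DIAD, THF, 0 °C) alkylates the unchelated, most acidic 4-OH to give (2S)-1-[2,6-dihydroxy-4-(prop-2-en-1-yloxy)phenyl]-2-methylbutan-1-one F5. Prenal with ethylenediammonium diacetate in refluxing toluene then passes through (2S)-1-[2-hydroxy-5-(3-methylbut-2-en-1-ylidene)-6-oxo-4-(prop-2-en-1-yloxy)cyclohexa-1,3-dien-1-yl]-2-methylbutan-1-one F6, which can close only through an oxygen next to the acyl group, to give (2S)-1-[7-hydroxy-2,2-dimethyl-5-(prop-2-en-1-yloxy)-2H-chromen-8-yl]-2-methylbutan-1-one F7. Pd(PPh3)4 with morpholine (THF, rt) removes the allyl group and delivers 7.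

Step 5. Anionic polymerisation of the methylidene malonate, or O-alkylation that does not revert, may consume the acceptor. The fallback reverses the polarity; it sets out from 7 and comes back at 10. A Mannich reaction of 7 with dimethylmethylideneammonium iodide (CH2Cl2, rt; NaHCO3 work-up) gives (2S)-1-{6-[(dimethylamino)methyl]-5,7-dihydroxy-2,2-dimethyl-2H-chromen-8-yl}-2-methylbutan-1-one F8. Heating F8 with an excess of di-tert-butyl malonate 8 (MeCN or toluene, 80 °C) expels dimethylamine to form (2S)-1-(7-hydroxy-2,2-dimethyl-6-methylidene-5-oxo-5,6-dihydro-2H-chromen-8-yl)-2-methylbutan-1-one F9, and the malonate adds to this o-quinone methide to give 10.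

**Further compounds**
F1 | step 10 | 4-methyl-3,5-dioxoheptanoyl chloride | CCC(=O)C(C)C(=O)CC(=O)Cl
F2 | step 10 | 6-ethyl-4-hydroxy-5-methyl-2H-pyran-2-one | CCc1oc(=O)cc(O)c1C
F3 | step 10 | 3-[(dimethylamino)methyl]-6-ethyl-4-hydroxy-5-methyl-2H-pyran-2-one | CCc1oc(=O)c(CN(C)C)c(O)c1C
F4 | step 10 | 6-ethyl-5-methyl-3-methylidene-2H-pyran-2,4(3H)-dione | CCC1=C(C)C(=O)C(=C)C(=O)O1
F5 | step 3 | (2S)-1-[2,6-dihydroxy-4-(prop-2-en-1-yloxy)phenyl]-2-methylbutan-1-one | CC[C@H](C)C(=O)c1c(O)cc(OCC=C)cc1O
F6 | step 3 | (2S)-1-[2-hydroxy-5-(3-methylbut-2-en-1-ylidene)-6-oxo-4-(prop-2-en-1-yloxy)cyclohexa-1,3-dien-1-yl]-2-methylbutan-1-one | CC[C@H](C)C(=O)C1=C(O)C=C(OCC=C)C(=CC=C(C)C)C1=O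
F7 | step 3 | (2S)-1-[7-hydroxy-2,2-dimethyl-5-(prop-2-en-1-yloxy)-2H-chromen-8-yl]-2-methylbutan-1-one | CC[C@H](C)C(=O)c1c(O)cc(OCC=C)c2c1OC(C)(C)C=C2
F8 | step 5 | (2S)-1-{6-[(dimethylamino)methyl]-5,7-dihydroxy-2,2-dimethyl-2H-chromen-8-yl}-2-methylbutan-1-one | CC[C@H](C)C(=O)c1c(O)c(CN(C)C)c(O)c2c1OC(C)(C)C=C2
F9 | step 5 | (2S)-1-(7-hydroxy-2,2-dimethyl-6-methylidene-5-oxo-5,6-dihydro-2H-chromen-8-yl)-2-methylbutan-1-one | CC[C@H](C)C(=O)C1=C(O)C(=C)C(=O)C2=C1OC(C)(C)C=C2
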